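**Retrosynthetic overview**
1. The C8–prenyl and C3'–prenyl bonds are both disconnected to aryl 1,1-dimethylallyl ethers, formed in one pot by a double aromatic Claisen ([3,3]) rearrangement as the last step.
2. The C3–OH is disconnected to a flavanone silyl enol ether (Rubottom oxidation), with the C2 aryl group directing the oxidant to give the 2,3-trans ketol.
3. The two tertiary allyl ethers come from Pd-catalysed O-allylation of both phenols; they also act as the phenol protecting groups during the oxidation.
4. The chromanone ring system and the C2 stereocentre are bought intact as natural (2S)-liquiritigenin. No ring is constructed; only the two cyclic six-membered Claisen transition states are involved.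

Assumption: natural (2S)-(–)-liquiritigenin (licorice flavanone) and tert-butyl 2-methylbut-3-en-2-yl carbonate are purchased; the ee of 1 is checked by chiral HPLC on receipt and again at compound 3.

**Step 1**
Reactants: 1, (2S)-7-hydroxy-2-(4-hydroxyphenyl)chroman-4-one [(–)-liquiritigenin]; 2, tert-butyl 2-methylbut-3-en-2-yl carbonate (3 equiv)
Product: 3, (2S)-7-(2-methylbut-3-en-2-yloxy)-2-[4-(2-methylbut-3-en-2-yloxy)phenyl]chroman-4-one
Conditions: Pd(PPh3)4 (5 mol %), THF, 0 °C, Ar
Reagents that add atoms: compound 2, C=CC(C)(C)OC(=O)OC(C)(C)C (supplies both 1,1-dimethylallyl groups; CO2 and t-BuOH are lost)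
Why: Decarboxylative Tsuji–Trost O-allylation, in which the phenoxides attack the more substituted terminus of the 1,1-dimethyl-π-allyl-Pd at low temperature to give the branched tertiary ethers under essentially neutral conditions that leave C2 untouched.

**Step 2**
Reactants: 3, bis(1,1-dimethylallyl) ether of liquiritigenin
Product: 4, trimethyl{[(2S)-7-(2-methylbut-3-en-2-yloxy)-2-[4-(2-methylbut-3-en-2-yloxy)phenyl]-2H-chromen-4-yl]oxy}silane (used crude)
Conditions: Et3N (3 equiv), then TMSOTf (1.3 equiv), CH2Cl2, –78 → 0 °C
Reagents that add atoms: TMSOTf, C[Si](C)(C)OS(=O)(=O)C(F)(F)F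
Why: Soft enolisation (O-silylation, then C3 deprotonation) gives the silyl enol ether without a free enolate, so the retro-oxa-Michael opening to the chalcone that would racemise C2 is avoided.

**Step 3**
Reactants: 4, TMS enol ether
Product: 5, (2R,3R)-3-hydroxy-7-(2-methylbut-3-en-2-yloxy)-2-[4-(2-methylbut-3-en-2-yloxy)phenyl]chroman-4-one
Conditions: DMDO (1.1 equiv, acetone), CH2Cl2, –78 → –30 °C; then TBAF/AcOH (1:1), THF, 0 °C
Reagents that add atoms: dimethyldioxirane, CC1(C)OO1 (delivers the C3 oxygen)
Why: Rubottom oxidation, in which DMDO epoxidises the electron-rich enol ether far faster than the monosubstituted vinyl groups and from the face anti to the C2 aryl group, giving the 2,3-trans (diequatorial, also thermodynamic) ketol; the spatial arrangement at C2 is unchanged and only its CIP descriptor switches from S to R.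

**Step 4**
Reactants: 5, (2R,3R)-3-hydroxy bis(1,1-dimethylallyl) ether
Product: 6, 3-hydroxyglabrol, (2R,3R)-3,7-dihydroxy-2-[4-hydroxy-3-(3-methylbut-2-enyl)phenyl]-8-(3-methylbut-2-enyl)chroman-4-one
Conditions: degassed o-xylene, BHT (cat.), 135–140 °C, Ar, base-washed glassware
Reagents that add atoms: none
Why: Double aromatic Claisen [3,3]-sigmatropic rearrangement turns each O–CMe2CH=CH2 into an ortho CH2CH=CMe2 and frees the phenol; ring B has equivalent ortho positions, and ring A reacts preferentially at C8 (higher C7–C8 bond order, as in 4-allyloxy-2-oxyaryl ketones), with the minor C6 isomer removed by chromatography; no stereocentre takes part.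

**Compound list**
1 | (2S)-(–)-liquiritigenin | Oc1ccc([C@H]2Oc3cc(O)ccc3C(=O)C2)cc1 | starting material
2 | tert-butyl 2-methylbut-3-en-2-yl carbonate | C=CC(C)(C)OC(=O)OC(C)(C)C | starting material
3 | (2S)-7,4'-bis(1,1-dimethylallyl) ether of liquiritigenin | C=CC(C)(C)Oc1ccc([C@H]2Oc3cc(OC(C)(C)C=C)ccc3C(=O)C2)cc1 | intermediate
4 | (2S)-4-trimethylsilyloxy-2H-chromene (enol ether of 3) | C=CC(C)(C)Oc1ccc([C@H]2Oc3cc(OC(C)(C)C=C)ccc3C(O[Si](C)(C)C)=C2)cc1 | intermediate
5 | (2R,3R)-3-hydroxy-7,4'-bis(1,1-dimethylallyloxy)flavanone | C=CC(C)(C)Oc1ccc([C@H]2Oc3cc(OC(C)(C)C=C)ccc3C(=O)[C@@H]2O)cc1 | intermediate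
6 | 3-hydroxyglabrol | CC(C)=CCc1cc([C@H]2Oc3c(ccc(O)c3CC=C(C)C)C(=O)[C@@H]2O)ccc1O | target

**Total steps:** 4. **Longest linear sequence:** 4.

**Steps most likely to fail**
1. Step 4 (C6 versus C8 regioisomers on ring A; thermal C2 epimerisation or dehydrogenation of the free ketol). Fallback: reverse the order. Rearrange 3 first to glabrol (no ketol present, and the known compound allows the regioisomer to be checked), protect both phenols as TBS ethers, hydroxylate C3 by direct lithium enolate oxidation with racemic Davis sulfonyloxaziridine (tolerates the prenyl olefins, unlike DMDO), then remove the silyl groups with HF·pyridine.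
2. Step 2 (TMSOTf ionising the tertiary allyl ethers or the C2–O1 bond, causing ether loss or racemisation). Fallback: hydroxylate before installing the ethers. Carry liquiritigenin as its bis-TBS ether through steps 2–3, desilylate to (2R,3R)-garbanzol, then apply the phenol-selective Pd reverse-prenylation to reach 5.
3. Step 1 (linear prenyl ether or C-allylation instead of the branched ether; partial racemisation through the phenoxide). Fallback: two-step propargyl route. Cu-catalysed O-alkylation with 3-chloro-3-methylbut-1-yne (CuCl2 cat., DBU, MeCN, 0 °C) to the bis(1,1-dimethylpropargyl) ether, then Lindlar semi-hydrogenation to 3.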